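The synthesis rests on disconnecting the C5=C6 alkene (halimane numbering) at the junction of rings A and B. A McMurry coupling of a 1,6-keto aldehyde, whose ketone is C5 of a preformed ring A and whose aldehyde is C6 at the end of the C10–C9–C8–C7 chain, closes ring B and installs the trisubstituted alkene in one operation. The precursor is a 2,2,6-trisubstituted cyclohexanone that already carries the four core stereocenters: C8 from a glutarate half-ester, C10 from an Ireland–Claisen rearrangement, C9 from a lactone-templated methylation, C4 from enolate alkylation anti to the C10 substituent. The side chain and C13 follow by B-alkyl Suzuki coupling and asymmetric hydrogenation.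

Key step: step 12

Remark: locants C1–C20 are the halimane locants of the target (C4 quaternary carbon bearing C18H2OAc, C5=C6 ring alkene, C8 methine with methyl C17, C9 quaternary carbon with methyl C20 and the C11–C16 side chain, C10 ring-fusion methine); compounds 1, 3 and 18 are taken as purchasable.

Step 1
Reactants: 1 1,4-dioxaspiro[4.5]dec-6-en-8-one
Product: 2 (8R)-1,4-dioxaspiro[4.5]dec-6-en-8-ol
Conditions: (S)-2-methyl-CBS-oxazaborolidine (10 mol %), BH3·SMe2, THF, −20 °C; MeOH quench
Reagents that add atoms: none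
Why: Corey–Bakshi–Shibata reduction, in which the oxazaborolidine–borane complex binds the enone carbonyl with the alkene arm as the large group and delivers hydride to one face, so that the (S)-catalyst should give the (R)-allylic alcohol from which C10 is later derived.

Step 2
Reactants: 2 (8R)-1,4-dioxaspiro[4.5]dec-6-en-8-ol; 3 (3R)-5-methoxy-3-methyl-5-oxopentanoic acid (methyl hydrogen (R)-3-methylglutarate)
Product: 4 5-[(8R)-1,4-dioxaspiro[4.5]dec-6-en-8-yl] 1-methyl (3S)-3-methylpentanedioate
Conditions: DCC, DMAP (cat.), CH2Cl2, 0 °C to rt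
Reagents that add atoms: none
Why: Steglich esterification of the free carboxyl group of 3 with the allylic alcohol, which leaves the methyl ester and the stereocenter that becomes C8 untouched.

Step 3
Reactants: 4 5-[(8R)-1,4-dioxaspiro[4.5]dec-6-en-8-yl] 1-methyl (3S)-3-methylpentanedioate
Product: 6 (3S)-2-[(6S)-1,4-dioxaspiro[4.5]dec-7-en-6-yl]-5-methoxy-3-methyl-5-oxopentanoic acid (C2 epimers), via bis(trimethylsilyl ketene acetal) 5 (not isolated)
Conditions: LiN(iPr)2 (2.4 equiv), Me3SiCl, THF, −78 °C, then 60 °C; aq. citric acid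
Reagents that add atoms: none
Why: Ireland–Claisen rearrangement, in which both ester α-positions are silylated but only the allylic silyl ketene acetal can undergo the [3,3] shift, whose suprafacial course on the cyclohexene forms the C9–C10 bond on the face of the departing oxygen and so transfers the carbinol configuration to C10, while C9 forms as a mixture that step 5 resets.

Step 4
Reactants: 6 (3S)-2-[(6S)-1,4-dioxaspiro[4.5]dec-7-en-6-yl]-5-methoxy-3-methyl-5-oxopentanoic acid
Product: 8 (4S)-3-[(6S)-1,4-dioxaspiro[4.5]dec-7-en-6-yl]-4-methyloxan-2-one (C3 epimers), via hydroxy acid 7 (not isolated)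
Conditions: LiBH4, THF, 0 °C to rt; 1 M HCl (0 °C, brief); then PPTS (cat.), toluene, 60 °C
Reagents that add atoms: none
Why: Chemoselective borohydride reduction of the methyl ester beside the lithium carboxylate followed by acid-catalysed lactonization of the δ-hydroxy acid gives the six-membered lactone that serves as the template for C9.

Step 5
Reactants: 8 (4S)-3-[(6S)-1,4-dioxaspiro[4.5]dec-7-en-6-yl]-4-methyloxan-2-one
Product: 9 (3R,4S)-3-[(6S)-1,4-dioxaspiro[4.5]dec-7-en-6-yl]-3,4-dimethyloxan-2-one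
Conditions: LiN(iPr)2, THF, −78 °C; MeI, DMPU, −78 to −30 °C
Reagents that add atoms: iodomethane, CI
Why: Lactone enolate alkylation, in which the C8 methyl group sits pseudoaxial next to the planar enolate carbon C9 so that iodomethane should enter trans to it and set the quaternary C9 with C20 trans to C17 on the lactone ring, which is the C8/C9 relationship of the target.

Step 6
Reactants: 9 (3R,4S)-3-[(6S)-1,4-dioxaspiro[4.5]dec-7-en-6-yl]-3,4-dimethyloxan-2-one
Product: 11 (3R,4S)-3,4-dimethyl-3-[(1S)-2-oxocyclohexyl]oxan-2-one, via saturated spiroacetal 10 (not isolated)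
Conditions: H2 (1 atm), 10% Pd/C, EtOAc, rt; then PPTS (cat.), acetone/H2O, 50 °C
Reagents that add atoms: water, O
Why: Heterogeneous hydrogenation of the cis-disubstituted ring alkene followed by mild acetal hydrolysis creates no stereocenter and uses a weak acid so that C10, now α to the ketone, should not enolize.

Step 7
Reactants: 11 (3R,4S)-3,4-dimethyl-3-[(1S)-2-oxocyclohexyl]oxan-2-one
Product: 12 (3R,4S)-3,4-dimethyl-3-[(1S)-3-methyl-2-oxocyclohexyl]oxan-2-one (epimers at the new methyl-bearing carbon C4)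
Conditions: LiN(iPr)2, THF, −78 °C; MeI, −78 to −20 °C
Reagents that add atoms: iodomethane, CI
Why: Kinetic enolate alkylation, in which the amide base removes a proton from the unhindered C4 methylene and not from the C10 methine shielded by the quaternary C9 (the lactone has no α-hydrogen), the configuration of the new center being irrelevant because it is enolized again in step 8.

Step 8
Reactants: 12 (3R,4S)-3,4-dimethyl-3-[(1S)-3-methyl-2-oxocyclohexyl]oxan-2-one
Product: 13 (3R,4S)-3-{(1S,3S)-3-[(benzyloxy)methyl]-3-methyl-2-oxocyclohexyl}-3,4-dimethyloxan-2-one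
Conditions: LiN(iPr)2, THF, −78 to 0 °C; BnOCH2Cl, −78 to −20 °C
Reagents that add atoms: benzyl chloromethyl ether, ClCOCc1ccccc1
Why: Enolate alkylation forming the quaternary C4, in which deprotonation again occurs at C4 and the chloromethyl ether should attack axially on the face opposite the bulky C10 substituent (1,3-induction across the carbonyl), placing the benzyloxymethyl group cis to H10 as the target requires.

Step 9
Reactants: 13 (3R,4S)-3-{(1S,3S)-3-[(benzyloxy)methyl]-3-methyl-2-oxocyclohexyl}-3,4-dimethyloxan-2-one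
Product: 14 (3R,4S)-3-{(1S,3S)-3-[(benzyloxy)methyl]-2-hydroxy-3-methylcyclohexyl}-3,4-dimethyloxan-2-ol (epimers at the lactol carbon C11 and the carbinol carbon C5)
Conditions: iBu2AlH (3 equiv), CH2Cl2, −78 °C
Reagents that add atoms: none
Why: Hydride reduction at low temperature should stop the α-quaternary lactone at the lactol stage (stable aluminium hemiacetal) and also reduce the ketone to the alcohol, which step 11 reoxidizes.

Step 10
Reactants: 14 (3R,4S)-3-{(1S,3S)-3-[(benzyloxy)methyl]-2-hydroxy-3-methylcyclohexyl}-3,4-dimethyloxan-2-ol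
Product: 15 (3S,4R)-4-{(1S,3S)-3-[(benzyloxy)methyl]-2-hydroxy-3-methylcyclohexyl}-3,4-dimethylhex-5-en-1-ol (carbinol epimers at C5)
Conditions: Ph3PCH3Br, KOtBu, THF, 0 °C to reflux
Reagents that add atoms: methyltriphenylphosphonium bromide, C[P+](c1ccccc1)(c1ccccc1)c1ccccc1.[Br-]
Why: Wittig methylenation of the aldehyde in equilibrium with the lactol unmasks the C11=C12 vinyl group on C9 and frees the C6 hydroxyl group in one operation.

Step 11
Reactants: 15 (3S,4R)-4-{(1S,3S)-3-[(benzyloxy)methyl]-2-hydroxy-3-methylcyclohexyl}-3,4-dimethylhex-5-en-1-ol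
Product: 16 (3S,4R)-4-{(1S,3S)-3-[(benzyloxy)methyl]-3-methyl-2-oxocyclohexyl}-3,4-dimethylhex-5-enal
Conditions: Dess–Martin periodinane, pyridine, CH2Cl2, 0 °C to rt
Reagents that add atoms: none
Why: Dess–Martin oxidation of both the primary C6 and the secondary C5 hydroxyl group should give the 1,6-keto aldehyde under buffered conditions that do not epimerize C10.

Step 12
Reactants: 16 (3S,4R)-4-{(1S,3S)-3-[(benzyloxy)methyl]-3-methyl-2-oxocyclohexyl}-3,4-dimethylhex-5-enal
Product: 17 (1R,2S,5R,8aS)-5-[(benzyloxy)methyl]-1-ethenyl-1,2,5-trimethyl-1,2,3,5,6,7,8,8a-octahydronaphthalene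
Conditions: TiCl3(DME)1.5, Zn–Cu couple, DME, reflux; 16 added over 30 h (syringe pump, high dilution)
Reagents that add atoms: none
Why: Low-valent titanium generated from TiCl3(DME)1.5 and Zn–Cu transfers single electrons to the aldehyde C6 and the ketone C5, the two titanium-bound ketyl carbons couple to a titanium pinacolate, and both C–O bonds are then cleaved on the metal at reflux to leave the C5=C6 double bond (intramolecular McMurry carbonyl coupling, the closest precedent being keto aldehyde cyclizations to 1-substituted cyclohexenes). Ring B closes as a six-membered carbocycle by direct union of the two carbonyl carbons, which are 1,6-related through C10, C9, C8 and C7, so the alkene can only lie between C5 and C6. No stereocenter is created; C4, C8 and C9 are not touched, and C10, the only one at risk because it is α to the ketone, is protected by the non-basic medium. The step needs intramolecular over intermolecular coupling, which syringe-pump addition at high dilution and the preorganization of the chain by the two fully substituted carbons C4 and C9 should secure, and the benzyl ether and the isolated vinyl group should be inert to the reagent.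

Step 13
Reactants: 18 but-2-yn-1-ol
Product: 19 (2Z)-3-iodobut-2-en-1-ol
Conditions: NaAlH2(OCH2CH2OMe)2, THF, 0 °C to rt; then I2, −78 to 0 °C
Reagents that add atoms: iodine, II
Why: Hydroxyl-directed trans-hydroalumination of the propargylic alcohol places aluminium at C3, and iodinolysis with retention should give the (Z)-iodoalkene.

Step 14
Reactants: 17 (1R,2S,5R,8aS)-5-[(benzyloxy)methyl]-1-ethenyl-1,2,5-trimethyl-1,2,3,5,6,7,8,8a-octahydronaphthalene; 19 (2Z)-3-iodobut-2-en-1-ol
Product: 21 (2Z)-5-{(1R,2S,5R,8aS)-5-[(benzyloxy)methyl]-1,2,5-trimethyl-1,2,3,5,6,7,8,8a-octahydronaphthalen-1-yl}-3-methylpent-2-en-1-ol, via B-alkyl-9-borabicyclononane 20 (not isolated)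
Conditions: 9-BBN, THF, rt; then 19, Pd(dppf)Cl2 (5 mol %), AsPh3, Cs2CO3, DMF/H2O, rt
Reagents that add atoms: none
Why: B-alkyl Suzuki–Miyaura coupling, in which 9-BBN adds only to the terminal vinyl group (anti-Markovnikov, the trisubstituted C5=C6 alkene being too hindered) and the primary alkylborane couples with the alkenyl iodide with retention of the (Z) geometry.

Step 15
Reactants: 21 (2Z)-5-{(1R,2S,5R,8aS)-5-[(benzyloxy)methyl]-1,2,5-trimethyl-1,2,3,5,6,7,8,8a-octahydronaphthalen-1-yl}-3-methylpent-2-en-1-ol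
Product: 22 (3R)-5-{(1R,2S,5R,8aS)-5-[(benzyloxy)methyl]-1,2,5-trimethyl-1,2,3,5,6,7,8,8a-octahydronaphthalen-1-yl}-3-methylpentan-1-ol
Conditions: Ru(OAc)2[(R)-BINAP] (1 mol %), H2 (30 atm), MeOH, rt
Reagents that add atoms: none
Why: Hydroxyl-directed asymmetric hydrogenation of an allylic alcohol (Noyori type), in which the (R)-BINAP complex should reduce the nerol-type (Z)-alkene to the (R)-configured C13, as in the reduction of nerol to (R)-citronellol, while the isolated C5=C6 alkene and the benzyl ether are left untouched.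

Step 16
Reactants: 22 (3R)-5-{(1R,2S,5R,8aS)-5-[(benzyloxy)methyl]-1,2,5-trimethyl-1,2,3,5,6,7,8,8a-octahydronaphthalen-1-yl}-3-methylpentan-1-ol
Product: 23 (3R)-5-{(1R,2S,5R,8aS)-5-[(benzyloxy)methyl]-1,2,5-trimethyl-1,2,3,5,6,7,8,8a-octahydronaphthalen-1-yl}-3-methylpentanoic acid
Conditions: TEMPO (cat.), PhI(OAc)2, MeCN/H2O, rt
Reagents that add atoms: water, O
Why: Oxoammonium (TEMPO) oxidation of the primary alcohol through the aldehyde hydrate to the carboxylic acid, which should not affect the benzyl ether, the trisubstituted alkene or the β-stereocenter C13.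

Step 17
Reactants: 23 (3R)-5-{(1R,2S,5R,8aS)-5-[(benzyloxy)methyl]-1,2,5-trimethyl-1,2,3,5,6,7,8,8a-octahydronaphthalen-1-yl}-3-methylpentanoic acid
Product: 24 (3R)-5-[(1R,2S,5R,8aS)-5-(hydroxymethyl)-1,2,5-trimethyl-1,2,3,5,6,7,8,8a-octahydronaphthalen-1-yl]-3-methylpentanoic acid
Conditions: Li, NH3 (l), THF, −78 °C; NH4Cl
Reagents that add atoms: none
Why: Dissolving-metal (Birch-type) cleavage of the benzyl ether, under which the carboxylate and the isolated trisubstituted alkene should not be reduced.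

Step 18
Reactants: 24 (3R)-5-[(1R,2S,5R,8aS)-5-(hydroxymethyl)-1,2,5-trimethyl-1,2,3,5,6,7,8,8a-octahydronaphthalen-1-yl]-3-methylpentanoic acid
Product: 26 (3R)-5-[(1R,2S,5R,8aS)-5-(acetyloxymethyl)-1,2,5-trimethyl-1,2,3,5,6,7,8,8a-octahydronaphthalen-1-yl]-3-methylpentanoic acid (CNP0148247.1), via mixed acetic carboxylic anhydride 25 (not isolated)
Conditions: Ac2O, pyridine, DMAP (cat.), CH2Cl2, rt; then H2O, THF
Reagents that add atoms: acetic anhydride, CC(=O)OC(C)=O; water, O
Why: DMAP-catalysed acyl transfer acetylates the neopentyl primary alcohol, and the mixed anhydride formed at the carboxyl group should be hydrolysed on aqueous work-up to return the free acid.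

Compound list
1 | 1,4-dioxaspiro[4.5]dec-6-en-8-one | O=C1C=CC2(CC1)OCCO2 | starting material
2 | (8R)-1,4-dioxaspiro[4.5]dec-6-en-8-ol | O[C@H]1C=CC2(CC1)OCCO2 | intermediate
3 | (3R)-5-methoxy-3-methyl-5-oxopentanoic acid | COC(=O)C[C@H](C)CC(=O)O | starting material
4 | 5-[(8R)-1,4-dioxaspiro[4.5]dec-6-en-8-yl] 1-methyl (3S)-3-methylpentanedioate | COC(=O)C[C@H](C)CC(=O)O[C@H]1C=CC2(CC1)OCCO2 | intermediate
5 | bis(trimethylsilyl ketene acetal) of 4, (3S)-1-[(8R)-1,4-dioxaspiro[4.5]dec-6-en-8-yloxy]-5-methoxy-3-methyl-1,5-bis(trimethylsilyloxy)penta-1,4-diene (alkene geometries not defined) | COC(O[Si](C)(C)C)=C[C@H](C)C=C(O[Si](C)(C)C)O[C@H]1C=CC2(CC1)OCCO2 | intermediate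
6 | (3S)-2-[(6S)-1,4-dioxaspiro[4.5]dec-7-en-6-yl]-5-methoxy-3-methyl-5-oxopentanoic acid (C2 epimers) | COC(=O)C[C@H](C)C(C(=O)O)[C@@H]1C=CCCC12OCCO2 | intermediate
7 | (3S)-2-[(6S)-1,4-dioxaspiro[4.5]dec-7-en-6-yl]-5-hydroxy-3-methylpentanoic acid (C2 epimers) | OCC[C@H](C)C(C(=O)O)[C@@H]1C=CCCC12OCCO2 | intermediate
8 | (4S)-3-[(6S)-1,4-dioxaspiro[4.5]dec-7-en-6-yl]-4-methyloxan-2-one (C3 epimers) | O=C1OCC[C@H](C)C1[C@@H]2C=CCCC23OCCO3 | intermediate
9 | (3R,4S)-3-[(6S)-1,4-dioxaspiro[4.5]dec-7-en-6-yl]-3,4-dimethyloxan-2-one | O=C1OCC[C@H](C)[C@]1(C)[C@@H]2C=CCCC23OCCO3 | intermediate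
10 | (3R,4S)-3-[(6S)-1,4-dioxaspiro[4.5]decan-6-yl]-3,4-dimethyloxan-2-one | O=C1OCC[C@H](C)[C@]1(C)[C@@H]2CCCCC23OCCO3 | intermediate
11 | (3R,4S)-3,4-dimethyl-3-[(1S)-2-oxocyclohexyl]oxan-2-one | O=C1OCC[C@H](C)[C@]1(C)[C@@H]2CCCCC2=O | intermediate
12 | (3R,4S)-3,4-dimethyl-3-[(1S)-3-methyl-2-oxocyclohexyl]oxan-2-one (epimers at the ring methyl carbon) | O=C1OCC[C@H](C)[C@]1(C)[C@@H]2CCCC(C)C2=O | intermediate
13 | (3R,4S)-3-{(1S,3S)-3-[(benzyloxy)methyl]-3-methyl-2-oxocyclohexyl}-3,4-dimethyloxan-2-one | O=C1OCC[C@H](C)[C@]1(C)[C@@H]2CCC[C@@](C)(COCc3ccccc3)C2=O | intermediate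
14 | (3R,4S)-3-{(1S,3S)-3-[(benzyloxy)methyl]-2-hydroxy-3-methylcyclohexyl}-3,4-dimethyloxan-2-ol (epimers at lactol and carbinol carbons) | OC1OCC[C@H](C)[C@]1(C)[C@@H]2CCC[C@@](C)(COCc3ccccc3)C2O | intermediate
15 | (3S,4R)-4-{(1S,3S)-3-[(benzyloxy)methyl]-2-hydroxy-3-methylcyclohexyl}-3,4-dimethylhex-5-en-1-ol (carbinol epimers) | OCC[C@H](C)[C@@](C)(C=C)[C@@H]1CCC[C@@](C)(COCc2ccccc2)C1O | intermediate
16 | (3S,4R)-4-{(1S,3S)-3-[(benzyloxy)methyl]-3-methyl-2-oxocyclohexyl}-3,4-dimethylhex-5-enal | O=CC[C@H](C)[C@@](C)(C=C)[C@@H]1CCC[C@@](C)(COCc2ccccc2)C1=O | intermediate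
17 | (1R,2S,5R,8aS)-5-[(benzyloxy)methyl]-1-ethenyl-1,2,5-trimethyl-1,2,3,5,6,7,8,8a-octahydronaphthalene | C(OCc3ccccc3)[C@]1(C)CCC[C@@H]2C1=CC[C@H](C)[C@@]2(C)C=C | intermediate
18 | but-2-yn-1-ol | CC#CCO | starting material
19 | (2Z)-3-iodobut-2-en-1-ol | C/C(I)=C/CO | intermediate
20 | 9-{2-[(1R,2S,5R,8aS)-5-[(benzyloxy)methyl]-1,2,5-trimethyl-1,2,3,5,6,7,8,8a-octahydronaphthalen-1-yl]ethyl}-9-borabicyclo[3.3.1]nonane | C(OCc3ccccc3)[C@]1(C)CCC[C@@H]2C1=CC[C@H](C)[C@@]2(C)CCB4C5CCCC4CCC5 | intermediate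
21 | (2Z)-5-{(1R,2S,5R,8aS)-5-[(benzyloxy)methyl]-1,2,5-trimethyl-1,2,3,5,6,7,8,8a-octahydronaphthalen-1-yl}-3-methylpent-2-en-1-ol | C(OCc3ccccc3)[C@]1(C)CCC[C@@H]2C1=CC[C@H](C)[C@@]2(C)CC/C(C)=C\CO | intermediate
22 | (3R)-5-{(1R,2S,5R,8aS)-5-[(benzyloxy)methyl]-1,2,5-trimethyl-1,2,3,5,6,7,8,8a-octahydronaphthalen-1-yl}-3-methylpentan-1-ol | C(OCc3ccccc3)[C@]1(C)CCC[C@@H]2C1=CC[C@H](C)[C@@]2(C)CC[C@@H](C)CCO | intermediate
23 | (3R)-5-{(1R,2S,5R,8aS)-5-[(benzyloxy)methyl]-1,2,5-trimethyl-1,2,3,5,6,7,8,8a-octahydronaphthalen-1-yl}-3-methylpentanoic acid | C(OCc3ccccc3)[C@]1(C)CCC[C@@H]2C1=CC[C@H](C)[C@@]2(C)CC[C@@H](C)CC(=O)O | intermediate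
24 | (3R)-5-[(1R,2S,5R,8aS)-5-(hydroxymethyl)-1,2,5-trimethyl-1,2,3,5,6,7,8,8a-octahydronaphthalen-1-yl]-3-methylpentanoic acid | OC[C@]1(C)CCC[C@@H]2C1=CC[C@H](C)[C@@]2(C)CC[C@@H](C)CC(=O)O | intermediate
25 | acetic (3R)-5-[(1R,2S,5R,8aS)-5-(acetyloxymethyl)-1,2,5-trimethyl-1,2,3,5,6,7,8,8a-octahydronaphthalen-1-yl]-3-methylpentanoic anhydride | CC(=O)OC[C@]1(C)CCC[C@@H]2C1=CC[C@H](C)[C@@]2(C)CC[C@@H](C)CC(=O)OC(C)=O | intermediate
26 | (3R)-5-[(1R,2S,5R,8aS)-5-(acetyloxymethyl)-1,2,5-trimethyl-1,2,3,5,6,7,8,8a-octahydronaphthalen-1-yl]-3-methylpentanoic acid (CNP0148247.1) | CC(=O)OC[C@]1(C)CCC[C@@H]2C1=CC[C@H](C)[C@@]2(C)CC[C@@H](C)CC(=O)O | target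

Total step count: 18. Longest linear sequence: 17 steps (steps 1 to 12 and 14 to 18; step 13 prepares the coupling partner 19).

Steps most likely to fail

Step 12 (key step). The reductive coupling may stall at the titanium pinacolate because deoxygenation at the hindered tertiary C5–O bond is slow, and long heating with Lewis-acidic titanium salts may epimerize C10 by enolization of the ketone. The fallback sets out from 16 and comes back at 17. Samarium diiodide (SmI2, THF, tBuOH, −78 °C) should effect a ketyl–aldehyde pinacol cyclization to the cis-diol (1R,2S,5S,8aS)-5-[(benzyloxy)methyl]-1-ethenyl-1,2,5-trimethyldecahydronaphthalene-4,4a-diol F1. Thiocarbonyldiimidazole (toluene, 110 °C) should convert it into the cyclic 4,4a-thionocarbonate of this diol F2. Heating F2 with 1,3-dimethyl-2-phenyl-1,3,2-diazaphospholidine (THF, 40 °C) should then bring about the stereospecific syn-elimination of a Corey–Winter olefination and deliver 17.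

Step 8. The hard chloromethyl ether may alkylate the hindered tetrasubstituted enolate on oxygen, enolization of the tertiary C4–H may be incomplete, and the facial bias may erode if the enolate reacts through a twist conformer. The fallback sets out from 12 and comes back at 13. Kinetic silylation (LiN(iPr)2, Me3SiCl, THF, −78 °C) should give the silyl enol ether (3R,4S)-3,4-dimethyl-3-[(1S)-3-methyl-2-(trimethylsilyloxy)cyclohex-2-en-1-yl]oxan-2-one F3. A Yb(OTf)3-catalysed Mukaiyama aldol reaction with aqueous formaldehyde (THF, rt) should add the hydroxymethyl group to C4 on the face opposite the C10 substituent and give (3R,4S)-3-[(1S,3S)-3-(hydroxymethyl)-3-methyl-2-oxocyclohexyl]-3,4-dimethyloxan-2-one F4. Acid-catalysed benzylation (benzyl 2,2,2-trichloroacetimidate, TfOH cat., CH2Cl2, 0 °C) avoids the retro-aldol pathway and should give 13.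

Step 3. The [3,3] shift has to form a bond next to the spiroacetal carbon and may be slow, so that the bis(silyl ketene acetal) is consumed by C-silylation, Claisen condensation or loss of the allylic carboxylate. The fallback sets out from 3 (and uses 2) and comes back at 8. Reduction of 3 with LiBH4 followed by acidification should give the lactone (4S)-4-methyloxan-2-one F5. O-Ethylation with Et3OBF4 and then NaOEt (EtOH, 0 °C) should give the cyclic ortho ester (4S)-2,2-diethoxy-4-methyloxane F6. Heating F6 with 2 and catalytic pivalic acid in xylene at 140 °C should exchange one ethoxy group for the allylic alcohol, lose ethanol to a cyclic ketene acetal and undergo a base-free Johnson–Claisen rearrangement with the same suprafacial transfer to C10, giving 8 directly.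

Further compounds
F1 | step 12 | (1R,2S,5S,8aS)-5-[(benzyloxy)methyl]-1-ethenyl-1,2,5-trimethyldecahydronaphthalene-4,4a-diol (4,4a-cis) | C(OCc3ccccc3)[C@]1(C)CCC[C@@H]2C1(O)C(O)C[C@H](C)[C@@]2(C)C=C
F2 | step 12 | cyclic 4,4a-thionocarbonate of F1 | C(OCc3ccccc3)[C@]1(C)CCC[C@@H]2C14OC(=S)OC4C[C@H](C)[C@@]2(C)C=C
F3 | step 8 | (3R,4S)-3,4-dimethyl-3-[(1S)-3-methyl-2-(trimethylsilyloxy)cyclohex-2-en-1-yl]oxan-2-one | O=C1OCC[C@H](C)[C@]1(C)[C@@H]2CCCC(C)=C2O[Si](C)(C)C
F4 | step 8 | (3R,4S)-3-[(1S,3S)-3-(hydroxymethyl)-3-methyl-2-oxocyclohexyl]-3,4-dimethyloxan-2-one | O=C1OCC[C@H](C)[C@]1(C)[C@@H]2CCC[C@@](C)(CO)C2=O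
F5 | step 3 | (4S)-4-methyloxan-2-one | O=C1C[C@@H](C)CCO1
F6 | step 3 | (4S)-2,2-diethoxy-4-methyloxane | CCOC1(OCC)C[C@@H](C)CCO1
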